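**Retrosynthetic overview**

- Feature: the central ring B (B1 carries the butanoyl group, B2/B4/B6 the hydroxyls, B3/B5 the CH2 bridges to rings A and C) has the oxygen pattern of a folded tetraketide. B6–B5–B4–B3–B2–B1 map onto C1–C6 of a 3,5,7-trioxodecanoate whose C2 and C4 already carry the two arylmethyl arms.
- Key disconnection: the B1–B6 bond, made by Claisen closure of chain C6 onto the ester carbon C1 of triketo ester 14. Rings A and C are bought as 1,3,5-trimethoxy-2-methylbenzene, so ring B is the only ring formed.
- 14 comes from ketal 13, which comes from γ-acylation (C4–C5) of the dianion of β-keto ester 8 with the ketal-masked Weinreb amide 11 (from methyl 3-oxohexanoate).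
- 8 takes its C4 arm from Friedel–Crafts conjugate addition of the arene to but-3-en-2-one followed by carbomethoxylation, and its C2 arm from Knoevenagel condensation with aldehyde 6 and hydrogenation. This avoids the self-condensing trimethoxybenzyl chloride.
- After ring closure: twofold Friedel–Crafts butanoylation of rings A and C while they are still methyl ethers, then sixfold demethylation with BBr3.

Key step: step 10

Remark: the target is achiral. The stereocentres at C2 and C4 of 8, 13 and 14 are formed without control and handled as diastereomer/tautomer mixtures, because both carbons become aromatic in step 10.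

**Step 1**
Reactants: 1 1,3,5-trimethoxy-2-methylbenzene; 2 but-3-en-2-one
Product: 3 4-(2,4,6-trimethoxy-3-methylphenyl)butan-2-one
Conditions: 1 (2 equiv), 2 (1 equiv), Sc(OTf)3 (5 mol %), MeCN, rt
Reagents that add atoms: none
Why: Friedel–Crafts conjugate addition (Michael-type hydroarylation) at one of the two equivalent free ring carbons, each activated by three methoxy groups; excess arene should hold the reaction at the mono-adduct.

**Step 2**
Reactants: 3 4-(2,4,6-trimethoxy-3-methylphenyl)butan-2-one
Product: 4 methyl 3-oxo-5-(2,4,6-trimethoxy-3-methylphenyl)pentanoate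
Conditions: NaH (2.2 equiv), (MeO)2CO, THF, reflux; then 1 M HCl, 0 °C
Reagents that add atoms: dimethyl carbonate, COC(=O)OC
Why: Claisen-type carbomethoxylation of a methyl ketone goes to the methyl carbon, because only that product is drained from the equilibrium as an unhindered, stabilised β-keto ester enolate.

**Step 3**
Reactants: 1 1,3,5-trimethoxy-2-methylbenzene
Product: 6 2,4,6-trimethoxy-3-methylbenzaldehyde, via aryl iminium chloride 5 (not isolated)
Conditions: POCl3, DMF, 0 °C → rt; then H2O
Reagents that add atoms: N,N-dimethylformamide, CN(C)C=O; water, O; phosphoryl chloride, O=P(Cl)(Cl)Cl (chloride counter-ion of 5 only)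
Why: Vilsmeier–Haack formylation at one of the two equivalent activated ring carbons, followed by hydrolysis of the iminium salt on work-up.

**Step 4**
Reactants: 4 methyl 3-oxo-5-(2,4,6-trimethoxy-3-methylphenyl)pentanoate; 6 2,4,6-trimethoxy-3-methylbenzaldehyde
Product: 7 methyl 3-oxo-5-(2,4,6-trimethoxy-3-methylphenyl)-2-[(2,4,6-trimethoxy-3-methylphenyl)methylidene]pentanoate (E/Z mixture)
Conditions: piperidine (cat.), AcOH (cat.), PhMe, reflux, Dean–Stark
Reagents that add atoms: none
Why: Knoevenagel condensation at C2, the only carbon of 4 with two doubly activated hydrogens, with a non-enolisable aldehyde, driven by azeotropic removal of water.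

**Step 5**
Reactants: 7 Knoevenagel adduct (E/Z mixture)
Product: 8 methyl 3-oxo-5-(2,4,6-trimethoxy-3-methylphenyl)-2-[(2,4,6-trimethoxy-3-methylphenyl)methyl]pentanoate (racemate)
Conditions: H2 (1 atm), Pd/C, EtOAc, rt
Reagents that add atoms: none
Why: catalytic hydrogenation of the electron-poor trisubstituted alkene; both alkene isomers converge, the aliphatic ketone, ester and aryl ethers should be untouched, and the new C2 centre is racemic and later destroyed.

**Step 6**
Reactants: 9 methyl 3-oxohexanoate
Product: 10 methyl 2-(2-propyl-1,3-dioxolan-2-yl)acetate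
Conditions: HOCH2CH2OH, TsOH·H2O (cat.), PhMe, reflux, Dean–Stark
Reagents that add atoms: ethylene glycol, OCCO
Why: acid-catalysed ketalisation with water removal masks the ketone, so the later acyl donor has no doubly activated methylene to quench a carbanion.

**Step 7**
Reactants: 10 methyl 2-(2-propyl-1,3-dioxolan-2-yl)acetate
Product: 11 N-methoxy-N-methyl-2-(2-propyl-1,3-dioxolan-2-yl)acetamide
Conditions: MeNH(OMe)·HCl, i-PrMgCl, THF, −20 → 0 °C; then aq. NH4Cl
Reagents that add atoms: N,O-dimethylhydroxylamine hydrochloride, CNOC.Cl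
Why: direct aminolysis of the ester by the chloromagnesium amide formed in the flask gives the Weinreb amide; the weakly basic magnesium amide should not trigger ring-opening elimination of the β-ketal.

**Step 8**
Reactants: 8 dibenzylated β-keto ester (racemate); 11 N-methoxy-N-methyl-2-(2-propyl-1,3-dioxolan-2-yl)acetamide
Product: 13 methyl 3,5-dioxo-6-(2-propyl-1,3-dioxolan-2-yl)-2,4-bis[(2,4,6-trimethoxy-3-methylphenyl)methyl]hexanoate (diastereomer mixture), via dilithium dianion 12 (not isolated)
Conditions: LiN(i-Pr)2 (2.05 equiv), THF, −78 → 0 °C; then 11 (1.2 equiv), −78 → −20 °C; aq. NH4Cl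
Reagents that add atoms: lithium diisopropylamide, CC(C)[N-]C(C)C.[Li+] (lithium of intermediate 12 only)
Why: β-keto ester dianion acylation (Huckin–Weiler type): the second deprotonation gives the γ-carbanion at C4, which adds to the Weinreb amide, and the chelated tetrahedral adduct blocks over-addition and proton exchange until the quench; the amide base is chosen so that the ring C–H between two methoxy groups is not lithiated, and the C2/C4 centres form unselectively, which is immaterial.

**Step 9**
Reactants: 13 ketal-masked diketo ester (diastereomer mixture)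
Product: 14 methyl 3,5,7-trioxo-2,4-bis[(2,4,6-trimethoxy-3-methylphenyl)methyl]decanoate (diastereomer and tautomer mixture)
Conditions: 1 M HCl, THF, rt; used directly
Reagents that add atoms: water, O
Why: acid hydrolysis of a dioxolane β to a ketone is fast under mild conditions that should leave the aryl methyl ethers and the methyl ester intact.

**Step 10**
Reactants: 14 methyl 3,5,7-trioxo-2,4-bis[(2,4,6-trimethoxy-3-methylphenyl)methyl]decanoate
Product: 16 1-[2,4,6-trihydroxy-3,5-bis[(2,4,6-trimethoxy-3-methylphenyl)methyl]phenyl]butan-1-one, via cyclohexanetrione tautomer 15 (not isolated)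
Conditions: Mg(OMe)2 (5 equiv), MeOH, reflux, Ar; then 1 M HCl, 0 °C
Reagents that add atoms: none
Why: Mg(OMe)2 turns 14 into a magnesium-chelated polyenolate in which the C6 carbanion, flanked by the C5 and C7 ketones, adds to the ester carbonyl C1 held and activated in a chelate with O3; loss of methoxide gives trione 15, which enolises irreversibly to the phloroglucinol. The closest known reaction is the base-induced Claisen (Dieckmann-type) cyclisation of 3,5,7-triketo esters to acylphloroglucinols. Ring B closes in a 6-exo-trig mode that forms the B1–B6 bond, with the butanoyl group and both arms already in place. No stereocentre is made, since C2 and C4 of the chain become sp2 carbons B5 and B3. The step needs Claisen folding rather than aldol folding (C2 onto C7) or methanolysis of the chain: the arylmethyl group on C2 makes the aldol adduct quaternary and unable to aromatise, so it should revert. Magnesium chelation keeps both β-dicarbonyl units as enolates that resist retro-Claisen attack, and any 2-pyranone formed by lactonisation should reopen under these conditions and drain into the aromatic product.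

**Step 11**
Reactants: 16 1-[2,4,6-trihydroxy-3,5-bis[(2,4,6-trimethoxy-3-methylphenyl)methyl]phenyl]butan-1-one
Product: 17 1-[3,5-bis[(3-butanoyl-2,4,6-trimethoxy-5-methylphenyl)methyl]-2,4,6-trihydroxyphenyl]butan-1-one
Conditions: PrCOCl (2.5 equiv), SnCl4, CH2Cl2, −20 → 0 °C; then 1 M HCl
Reagents that add atoms: butanoyl chloride, CCCC(=O)Cl
Why: Friedel–Crafts acylation at the single unsubstituted carbon of rings A and C, each activated by two ortho and one para methoxy group, while ring B has no free position; acylating before demethylation keeps every ring deactivated by an acyl group during the final acid step.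

**Step 12**
Reactants: 17 bis-butanoylated hexamethyl ether
Product: 18 1-[3,5-bis[(3-butanoyl-2,4,6-trihydroxy-5-methylphenyl)methyl]-2,4,6-trihydroxyphenyl]butan-1-one (target)
Conditions: BBr3 (excess), CH2Cl2, −78 °C → rt, Ar; then H2O, 0 °C
Reagents that add atoms: none
Why: BBr3 ether cleavage (boron complexation, then demethylation by bromide) removes all six methyl groups, helped by the ortho carbonyls; aryl ketones and the acyl-deactivated diarylmethane bridges should tolerate the conditions at or below room temperature.

**Compound list**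

1 | 1,3,5-trimethoxy-2-methylbenzene | Cc1c(OC)cc(OC)cc1OC | starting material
2 | but-3-en-2-one | CC(=O)C=C | starting material
3 | 4-(2,4,6-trimethoxy-3-methylphenyl)butan-2-one | CC(=O)CCc1c(OC)cc(OC)c(C)c1OC | intermediate
4 | methyl 3-oxo-5-(2,4,6-trimethoxy-3-methylphenyl)pentanoate | COC(=O)CC(=O)CCc1c(OC)cc(OC)c(C)c1OC | intermediate
5 | N,N-dimethyl-1-(2,4,6-trimethoxy-3-methylphenyl)methaniminium chloride (not isolated) | C[N+](C)=Cc1c(OC)cc(OC)c(C)c1OC.[Cl-] | intermediate
6 | 2,4,6-trimethoxy-3-methylbenzaldehyde | O=Cc1c(OC)cc(OC)c(C)c1OC | intermediate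
7 | methyl 3-oxo-5-(2,4,6-trimethoxy-3-methylphenyl)-2-[(2,4,6-trimethoxy-3-methylphenyl)methylidene]pentanoate (E/Z mixture) | COC(=O)C(=Cc1c(OC)cc(OC)c(C)c1OC)C(=O)CCc1c(OC)cc(OC)c(C)c1OC | intermediate
8 | methyl 3-oxo-5-(2,4,6-trimethoxy-3-methylphenyl)-2-[(2,4,6-trimethoxy-3-methylphenyl)methyl]pentanoate (racemate) | COC(=O)C(Cc1c(OC)cc(OC)c(C)c1OC)C(=O)CCc1c(OC)cc(OC)c(C)c1OC | intermediate
9 | methyl 3-oxohexanoate | CCCC(=O)CC(=O)OC | starting material
10 | methyl 2-(2-propyl-1,3-dioxolan-2-yl)acetate | CCCC1(CC(=O)OC)OCCO1 | intermediate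
11 | N-methoxy-N-methyl-2-(2-propyl-1,3-dioxolan-2-yl)acetamide | CCCC1(CC(=O)N(C)OC)OCCO1 | intermediate
12 | dilithium dianion (C2 enolate, C4 carbanion) of 8 (not isolated) | [Li+].[Li+].COC([O-])=C(Cc1c(OC)cc(OC)c(C)c1OC)C([O-])=CCc1c(OC)cc(OC)c(C)c1OC | intermediate
13 | methyl 3,5-dioxo-6-(2-propyl-1,3-dioxolan-2-yl)-2,4-bis[(2,4,6-trimethoxy-3-methylphenyl)methyl]hexanoate (diastereomer mixture) | CCCC1(CC(=O)C(Cc2c(OC)cc(OC)c(C)c2OC)C(=O)C(Cc2c(OC)cc(OC)c(C)c2OC)C(=O)OC)OCCO1 | intermediate
14 | methyl 3,5,7-trioxo-2,4-bis[(2,4,6-trimethoxy-3-methylphenyl)methyl]decanoate (diastereomer mixture) | CCCC(=O)CC(=O)C(Cc1c(OC)cc(OC)c(C)c1OC)C(=O)C(Cc1c(OC)cc(OC)c(C)c1OC)C(=O)OC | intermediate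
15 | 2-butanoyl-4,6-bis[(2,4,6-trimethoxy-3-methylphenyl)methyl]cyclohexane-1,3,5-trione (not isolated) | CCCC(=O)C1C(=O)C(Cc2c(OC)cc(OC)c(C)c2OC)C(=O)C(Cc2c(OC)cc(OC)c(C)c2OC)C1=O | intermediate
16 | 1-[2,4,6-trihydroxy-3,5-bis[(2,4,6-trimethoxy-3-methylphenyl)methyl]phenyl]butan-1-one | CCCC(=O)c1c(O)c(Cc2c(OC)cc(OC)c(C)c2OC)c(O)c(Cc2c(OC)cc(OC)c(C)c2OC)c1O | intermediate
17 | 1-[3,5-bis[(3-butanoyl-2,4,6-trimethoxy-5-methylphenyl)methyl]-2,4,6-trihydroxyphenyl]butan-1-one | CCCC(=O)c1c(O)c(Cc2c(OC)c(C)c(OC)c(C(=O)CCC)c2OC)c(O)c(Cc2c(OC)c(C)c(OC)c(C(=O)CCC)c2OC)c1O | intermediate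
18 | 1-[3,5-bis[(3-butanoyl-2,4,6-trihydroxy-5-methylphenyl)methyl]-2,4,6-trihydroxyphenyl]butan-1-one | CCCC(=O)c1c(O)c(C)c(O)c(Cc2c(O)c(Cc3c(O)c(C)c(O)c(C(=O)CCC)c3O)c(O)c(C(=O)CCC)c2O)c1O | target

**Step count**

Total: 12 steps. Longest linear sequence: 9 steps (steps 1, 2, 4, 5, 8, 9, 10, 11, 12).

**Steps most likely to fail**

1. Step 10. The chain may be cut by methoxide (retro-Claisen cleavage at C3 or C5) or fold by lactonisation or aldol closure faster than the Claisen closure. The fallback buys ring B instead of making it. It sets out from 6, which NaBH4 in MeOH at 0 °C should reduce to (2,4,6-trimethoxy-3-methylphenyl)methanol F1. F1 (2.2 equiv, added slowly to limit self-condensation at its own free ring carbon) would then be used in an acid-catalysed twofold Friedel–Crafts benzylation (TsOH cat., MeCN, 0 °C → rt) of purchased 1-(2,4,6-trihydroxyphenyl)butan-1-one F2, whose only two free ring carbons take the arms. The route is rejoined at 16.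

2. Step 8. The hindered secondary carbanion at C4 may attack the amide slowly, so that proton transfer to the amide and ring-opening elimination of the ketal take over. The fallback replaces acylation by aldol addition and oxidation. It sets out from 10, which i-Bu2AlH in CH2Cl2 at −78 °C should reduce to 2-(2-propyl-1,3-dioxolan-2-yl)acetaldehyde F3. Dianion 12 (from 8 as in step 8) should add to F3 at −78 °C to give methyl 5-hydroxy-3-oxo-6-(2-propyl-1,3-dioxolan-2-yl)-2,4-bis[(2,4,6-trimethoxy-3-methylphenyl)methyl]hexanoate F4 as a diastereomer mixture. Oxidation of the β-hydroxy ketone with IBX (EtOAc, 70 °C) would return to the route at 13.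

3. Step 11. The acylium ion may attack a bridge-bearing carbon and cut a diarylmethane link, the ring B phenols may be O-acylated (a K2CO3/MeOH treatment would correct that), or the second acylation may stall. The fallback reverses the order and changes the acylation mechanism. It sets out from 16, which BBr3 (CH2Cl2, −78 °C → rt) should demethylate to 1-[2,4,6-trihydroxy-3,5-bis[(2,4,6-trihydroxy-3-methylphenyl)methyl]phenyl]butan-1-one F5. Heating F5 with butanoic acid and BF3·OEt2 (phenol ester formation and Fries-type shift, the classical C-acylation of phloroglucinols) should place the acyl group on the only free carbon of rings A and C. The route is rejoined at 18, and step 12 is then not needed.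

**Further compounds**

F1 | step 10 | (2,4,6-trimethoxy-3-methylphenyl)methanol | OCc1c(OC)cc(OC)c(C)c1OC
F2 | step 10 | 1-(2,4,6-trihydroxyphenyl)butan-1-one (purchased) | CCCC(=O)c1c(O)cc(O)cc1O
F3 | step 8 | 2-(2-propyl-1,3-dioxolan-2-yl)acetaldehyde | CCCC1(CC=O)OCCO1
F4 | step 8 | methyl 5-hydroxy-3-oxo-6-(2-propyl-1,3-dioxolan-2-yl)-2,4-bis[(2,4,6-trimethoxy-3-methylphenyl)methyl]hexanoate (diastereomer mixture) | CCCC1(CC(O)C(Cc2c(OC)cc(OC)c(C)c2OC)C(=O)C(Cc2c(OC)cc(OC)c(C)c2OC)C(=O)OC)OCCO1
F5 | step 11 | 1-[2,4,6-trihydroxy-3,5-bis[(2,4,6-trihydroxy-3-methylphenyl)methyl]phenyl]butan-1-one | CCCC(=O)c1c(O)c(Cc2c(O)cc(O)c(C)c2O)c(O)c(Cc2c(O)cc(O)c(C)c2O)c1O
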